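## Retrosynthetic overview

- Target 15 ⇐ 14 (C6 ketone reduction, cis to the acetate) ⇐ 13 (α'-acetoxylation at C7) ⇐ 12 (catalyst-controlled vinylation of the side-chain methyl ketone, C13).
- Ring A ⇐ cation–olefin cyclisation (C4–C5 bond) of the 3-homoprenyl cyclohexenone 11; ring B is there from the start, ring A is closed second.
- 11 ⇐ Stork–Danheiser chemistry on vinylogous ester 2: C9 alkylated twice (side chain, then methyl anti to the C8 methyl), then 1,2-addition and carbonyl transposition.
- 2 ⇐ achiral 5-methylcyclohexane-1,3-dione 1 by a chiral Brønsted acid-catalysed desymmetrising enol etherification that sets C8, the centre that relays to C9, C7 and C6.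

Assumption: atom labels follow halimane numbering (ring A = C1–C5, C10; ring B = C5–C10; side chain C11–C16), and the SMILES is read as (6S,7R,8S,9R,13R), i.e. 6-OH cis to 7-OAc, 7-OAc trans to the C8 methyl, C8 methyl cis to the C9 side chain.

## Route

Step 1
Reactants: 1 5-methylcyclohexane-1,3-dione
Product: 2 (5R)-3-ethoxy-5-methylcyclohex-2-en-1-one
Conditions: chiral BINOL-derived N-triflyl imidodiphosphorimidate Brønsted acid (IDPi, 3 mol%, antipode giving 5R), EtOH (1.5 equiv), 5 Å MS, CHCl3, 0 °C
Reagents that add atoms: ethanol, CCO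
Why: Proposed new method: catalytic asymmetric desymmetrising enol etherification (vinylogous Fischer esterification), in which the confined chiral acid protonates the enol of 1 to a Cs-symmetric 1,3-dihydroxycyclohexenyl cation paired with the chiral anion, the anion pocket reads the ring methyl and lets ethanol add to only one of the two enantiotopic oxygen-bearing termini, and water is lost irreversibly onto the sieves, so the methyl-bearing carbon (C8) becomes a stereocentre (R) although no bond to it is made; the closest known reaction types are the achiral acid-catalysed etherification of cyclic 1,3-diones and chiral Brønsted acid-catalysed asymmetric acetalisation.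

Step 2
Reactants: 2 (5R)-3-ethoxy-5-methylcyclohex-2-en-1-one; 3 2-(2-bromoethyl)-2-methyl-1,3-dioxolane
Product: 5 (5R,6S)-3-ethoxy-5-methyl-6-[2-(2-methyl-1,3-dioxolan-2-yl)ethyl]cyclohex-2-en-1-one, via kinetic lithium dienolate 4 (not isolated)
Conditions: LiN(iPr)2, THF, −78 °C; then 3, DMPU, −78 → 0 °C
Reagents that add atoms: none
Why: Stork–Danheiser kinetic α'-deprotonation of the vinylogous ester and SN2 alkylation of the dienolate at C9 with the primary bromide, the chain entering anti to the C8 methyl; this C9 configuration is provisional because the centre is planarised again in step 3.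

Step 3
Reactants: 5 (5R,6S)-3-ethoxy-5-methyl-6-[2-(2-methyl-1,3-dioxolan-2-yl)ethyl]cyclohex-2-en-1-one
Product: 7 (5R,6R)-3-ethoxy-5,6-dimethyl-6-[2-(2-methyl-1,3-dioxolan-2-yl)ethyl]cyclohex-2-en-1-one, via tetrasubstituted lithium dienolate 6 (not isolated)
Conditions: LiN(iPr)2, THF, −78 → −30 °C; then MeI, −78 → 0 °C
Reagents that add atoms: iodomethane, CI
Why: Second Stork–Danheiser α'-alkylation, in which the C8 methyl of the tetrasubstituted dienolate sits pseudoaxial to escape A(1,2) strain with the C9 chain and shields one face, so MeI adds anti to it and fixes the quaternary C9 with its methyl trans and its side chain cis to the C8 methyl (substrate control from the step 1 stereocentre).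

Step 4
Reactants: 7 (5R,6R)-3-ethoxy-5,6-dimethyl-6-[2-(2-methyl-1,3-dioxolan-2-yl)ethyl]cyclohex-2-en-1-one; 8 5-bromo-2-methylpent-2-ene
Product: 11 (4R,5R)-4,5-dimethyl-3-(4-methylpent-3-en-1-yl)-4-(3-oxobutyl)cyclohex-2-en-1-one, via (4-methylpent-3-en-1-yl)magnesium bromide 9 (not isolated), via tertiary carbinol adduct 10 (not isolated)
Conditions: 8, Mg, THF, rt; then 7, CeCl3, THF, −78 → 0 °C; then 1 M HCl, THF, rt
Reagents that add atoms: water, O
Why: Stork–Danheiser 1,2-addition and transposition, in which the CeCl3-activated Grignard reagent adds to the neopentyl vinylogous-ester carbonyl (C10) without enolisation and aqueous acid ionises the tertiary allylic carbinol, hydrolyses the enol ether to the transposed enone (C6 ketone) and cleaves the dioxolane in the same flask, leaving C8 and C9 untouched.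

Step 5
Reactants: 11 (4R,5R)-4,5-dimethyl-3-(4-methylpent-3-en-1-yl)-4-(3-oxobutyl)cyclohex-2-en-1-one
Product: 12 (3R,4R)-3,4,8,8-tetramethyl-4-(3-oxobutyl)-3,4,5,6,7,8-hexahydronaphthalen-1(2H)-one
Conditions: CF3SO3H (0.3 equiv), (CF3)2CHOH/CH2Cl2 1:4, 0 °C → rt
Reagents that add atoms: none
Why: Brønsted acid-mediated cation–olefin cyclisation of the cyclogeranyl type, in which reversible Markovnikov protonation of the trisubstituted alkene gives the tertiary C4 cation, the enone α-carbon C5 captures it 6-endo (directly or through the dienol) and loss of the C5 proton leaves the tetrasubstituted conjugated C5=C10 enone of ring A; elimination of the cation is reversible whereas C–C bond formation is not, and no stereocentre is made or touched.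

Step 6
Reactants: 12 (3R,4R)-3,4,8,8-tetramethyl-4-(3-oxobutyl)-3,4,5,6,7,8-hexahydronaphthalen-1(2H)-one
Product: 13 (3R,4R)-4-[(3R)-3-hydroxy-3-methylpent-4-en-1-yl]-3,4,8,8-tetramethyl-3,4,5,6,7,8-hexahydronaphthalen-1(2H)-one
Conditions: Zn(CH=CH2)2 (2 equiv), Ti(OiPr)4 (1.2 equiv), chiral trans-1,2-diaminocyclohexane bis(hydroxycamphorsulfonamide) ligand (10 mol%, antipode giving 13R), toluene/hexane, rt; then H2O
Reagents that add atoms: divinylzinc, C=C[Zn]C=C
Why: Catalytic asymmetric vinylation of a ketone (titanium–bis(sulfonamide) diol-catalysed organozinc 1,2-addition), in which the unhindered methyl ketone reacts while the tetrasubstituted C6 enone carbonyl flanked by the gem-dimethyl group does not, and the remote C13 carbinol centre (R) is set by the catalyst alone.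

Step 7
Reactants: 13 (3R,4R)-4-[(3R)-3-hydroxy-3-methylpent-4-en-1-yl]-3,4,8,8-tetramethyl-3,4,5,6,7,8-hexahydronaphthalen-1(2H)-one
Product: 14 (2R,3S,4R)-4-[(3R)-3-hydroxy-3-methylpent-4-en-1-yl]-3,4,8,8-tetramethyl-1-oxo-1,2,3,4,5,6,7,8-octahydronaphthalen-2-yl acetate
Conditions: Mn(OAc)3·2H2O (3 equiv), dry benzene, reflux (Dean–Stark)
Reagents that add atoms: manganese triacetate, CC(=O)[O-].CC(=O)[O-].CC(=O)[O-].[Mn+3]
Why: Mn(OAc)3 α'-acetoxylation of an enone, in which the manganese enolate formed at the only α'-position (C7) takes up acetate on the face opposite the adjacent C8 methyl, and since C7 stays epimerisable the trans-diequatorial 7-acetoxy/8-methyl isomer (7R) is also the thermodynamic one.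

Step 8
Reactants: 14 (2R,3S,4R)-4-[(3R)-3-hydroxy-3-methylpent-4-en-1-yl]-3,4,8,8-tetramethyl-1-oxo-1,2,3,4,5,6,7,8-octahydronaphthalen-2-yl acetate
Product: 15 (1S,2R,3S,4R)-1-hydroxy-4-[(3R)-3-hydroxy-3-methylpent-4-en-1-yl]-3,4,8,8-tetramethyl-1,2,3,4,5,6,7,8-octahydronaphthalen-2-yl acetate
Conditions: LiBH(s-Bu)3 (2 equiv), THF, −78 °C; AcOH quench at −78 °C
Reagents that add atoms: none
Why: Diastereoselective ketone reduction with a bulky trialkylborohydride, which attacks the C6 carbonyl along the equatorial trajectory and places the new hydroxyl pseudoaxial (6S), cis to the equatorial C7 acetate and free of peri strain with the C4 gem-dimethyl group; the cold AcOH quench suppresses 1,2-acyl migration and the ester and alkenes are inert at −78 °C.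

## Compound list

1 | 5-methylcyclohexane-1,3-dione | CC1CC(=O)CC(=O)C1 | starting material
2 | (5R)-3-ethoxy-5-methylcyclohex-2-en-1-one | CCOC1=CC(=O)C[C@H](C)C1 | intermediate
3 | 2-(2-bromoethyl)-2-methyl-1,3-dioxolane | CC1(CCBr)OCCO1 | starting material
4 | kinetic lithium dienolate of 2 (O-lithiated, C6 deprotonated, methyl centre unchanged) | CCOC1=CC(O[Li])=C[C@H](C)C1 | intermediate
5 | (5R,6S)-3-ethoxy-5-methyl-6-[2-(2-methyl-1,3-dioxolan-2-yl)ethyl]cyclohex-2-en-1-one (5,6-trans) | CCOC1=CC(=O)[C@@H](CCC2(C)OCCO2)[C@H](C)C1 | intermediate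
6 | tetrasubstituted lithium dienolate of 5 (O-lithiated, C6 planar, methyl centre unchanged) | CCOC1=CC(O[Li])=C(CCC2(C)OCCO2)[C@H](C)C1 | intermediate
7 | (5R,6R)-3-ethoxy-5,6-dimethyl-6-[2-(2-methyl-1,3-dioxolan-2-yl)ethyl]cyclohex-2-en-1-one (methyls trans) | CCOC1=CC(=O)[C@](C)(CCC2(C)OCCO2)[C@H](C)C1 | intermediate
8 | 5-bromo-2-methylpent-2-ene | CC(C)=CCCBr | starting material
9 | (4-methylpent-3-en-1-yl)magnesium bromide | CC(C)=CCC[Mg]Br | intermediate
10 | (5R,6R)-3-ethoxy-5,6-dimethyl-1-(4-methylpent-3-en-1-yl)-6-[2-(2-methyl-1,3-dioxolan-2-yl)ethyl]cyclohex-2-en-1-ol (tertiary carbinol adduct, C1 epimers) | CCOC1=CC(O)(CCC=C(C)C)[C@](C)(CCC2(C)OCCO2)[C@H](C)C1 | intermediate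
11 | (4R,5R)-4,5-dimethyl-3-(4-methylpent-3-en-1-yl)-4-(3-oxobutyl)cyclohex-2-en-1-one | O=C1C=C(CCC=C(C)C)[C@](C)(CCC(C)=O)[C@H](C)C1 | intermediate
12 | (3R,4R)-3,4,8,8-tetramethyl-4-(3-oxobutyl)-3,4,5,6,7,8-hexahydronaphthalen-1(2H)-one | CC(=O)CC[C@@]1(C)C2=C(C(=O)C[C@H]1C)C(C)(C)CCC2 | intermediate
13 | (3R,4R)-4-[(3R)-3-hydroxy-3-methylpent-4-en-1-yl]-3,4,8,8-tetramethyl-3,4,5,6,7,8-hexahydronaphthalen-1(2H)-one | C=C[C@](C)(O)CC[C@@]1(C)C2=C(C(=O)C[C@H]1C)C(C)(C)CCC2 | intermediate
14 | (2R,3S,4R)-4-[(3R)-3-hydroxy-3-methylpent-4-en-1-yl]-3,4,8,8-tetramethyl-1-oxo-1,2,3,4,5,6,7,8-octahydronaphthalen-2-yl acetate | C=C[C@](C)(O)CC[C@@]1(C)C2=C(C(=O)[C@H](OC(C)=O)[C@H]1C)C(C)(C)CCC2 | intermediate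
15 | (1S,2R,3S,4R)-1-hydroxy-4-[(3R)-3-hydroxy-3-methylpent-4-en-1-yl]-3,4,8,8-tetramethyl-1,2,3,4,5,6,7,8-octahydronaphthalen-2-yl acetate (CNP0126002.3) | C=C[C@](C)(O)CC[C@@]1(C)C2=C([C@H](O)[C@H](OC(C)=O)[C@H]1C)C(C)(C)CCC2 | target

## Step count and risks

Total step count: 8. Longest linear sequence: 8 steps (1 → 15); compounds 3 and 8 are commercial.

The three steps most likely to fail:

Step 1, the proposed new desymmetrisation. The catalyst must tell apart two enantiotopic carbonyl termini by a methyl group three bonds away. The product can also lose ee by re-entering the symmetric dialkoxyallyl cation if the reaction is left too long. The fallback uses known chemistry and sets out from 1. Classical etherification (EtOH, p-TsOH, toluene, Dean–Stark) gives racemic 3-ethoxy-5-methylcyclohex-2-en-1-one F1. Preparative chiral-phase SFC delivers the R enantiomer, and the route is rejoined at 2. The unwanted (5S)-3-ethoxy-5-methylcyclohex-2-en-1-one F2 is hydrolysed with 1 M HCl back to achiral 1 and recycled, so no material is lost to the resolution.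

Step 5, ring A closure. The enone α-carbon is a weak nucleophile, and the transient C10 cation next to the quaternary C9 could undergo a 1,2-methyl shift. The side-chain ketone could also enter aldol chemistry under acid. The fallback replaces the cationic closure by a Pd-catalysed reductive Heck cyclisation and sets out from 7. Commercial 5-bromo-2-methylpent-1-ene and Mg give (4-methylpent-4-en-1-yl)magnesium bromide F3, which adds to 7 (CeCl3, THF) to give the tertiary carbinol adduct F4. 1 M HCl turns this into (4R,5R)-4,5-dimethyl-3-(4-methylpent-4-en-1-yl)-4-(3-oxobutyl)cyclohex-2-en-1-one F5. α-Iodination (I2, pyridine, CH2Cl2) gives (4R,5R)-2-iodo-4,5-dimethyl-3-(4-methylpent-4-en-1-yl)-4-(3-oxobutyl)cyclohex-2-en-1-one F6. Pd(OAc)2, PPh3, HCO2Na and Et4NCl in DMF at 80 °C then effect 6-exo carbopalladation of the 1,1-disubstituted alkene. The resulting neopentyl-type alkylpalladium has no β-hydrogen and is reduced by formate, so the new quaternary C4 carries both methyl groups and the route is rejoined at 12.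

Step 6, the asymmetric vinylation. The catalyst has to distinguish the methyl group from the CH2CH2 chain of a dialkyl ketone, and unsubstituted divinylzinc is a less proven partner than substituted vinylzinc reagents. Any error appears as a C13 epimer that is hard to separate because the centre is remote from the ring. The fallback uses known chemistry in two operations and sets out from 12. Catalytic asymmetric Corey–Chaykovsky epoxidation of the methyl ketone (dimethyloxosulfonium methylide, LaLi3(binaphthoxide)3 5 mol%, triarylphosphine oxide additive, 5 Å MS, THF, rt) gives (3R,4R)-3,4,8,8-tetramethyl-4-{2-[(2R)-2-methyloxiran-2-yl]ethyl}-3,4,5,6,7,8-hexahydronaphthalen-1(2H)-one F7. Excess dimethylsulfonium methylide (Me3SI, n-BuLi, THF, −10 °C → rt) opens the epoxide at its CH2 terminus and the sulfonium alkoxide eliminates to the one-carbon-homologated tertiary vinyl carbinol. C13 is not touched in this opening, and the route is rejoined at 13.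

## Further compounds

F1 | step 1 | racemic 3-ethoxy-5-methylcyclohex-2-en-1-one | CCOC1=CC(=O)CC(C)C1
F2 | step 1 | (5S)-3-ethoxy-5-methylcyclohex-2-en-1-one | CCOC1=CC(=O)C[C@@H](C)C1
F3 | step 5 | (4-methylpent-4-en-1-yl)magnesium bromide | C=C(C)CCC[Mg]Br
F4 | step 5 | (5R,6R)-3-ethoxy-5,6-dimethyl-1-(4-methylpent-4-en-1-yl)-6-[2-(2-methyl-1,3-dioxolan-2-yl)ethyl]cyclohex-2-en-1-ol (tertiary carbinol adduct, C1 epimers) | CCOC1=CC(O)(CCCC(C)=C)[C@](C)(CCC2(C)OCCO2)[C@H](C)C1
F5 | step 5 | (4R,5R)-4,5-dimethyl-3-(4-methylpent-4-en-1-yl)-4-(3-oxobutyl)cyclohex-2-en-1-one | O=C1C=C(CCCC(C)=C)[C@](C)(CCC(C)=O)[C@H](C)C1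
F6 | step 5 | (4R,5R)-2-iodo-4,5-dimethyl-3-(4-methylpent-4-en-1-yl)-4-(3-oxobutyl)cyclohex-2-en-1-one | O=C1C(I)=C(CCCC(C)=C)[C@](C)(CCC(C)=O)[C@H](C)C1
F7 | step 6 | (3R,4R)-3,4,8,8-tetramethyl-4-{2-[(2R)-2-methyloxiran-2-yl]ethyl}-3,4,5,6,7,8-hexahydronaphthalen-1(2H)-one | C1[C@](C)(O1)CC[C@@]2(C)C3=C(C(=O)C[C@H]2C)C(C)(C)CCC3
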